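The pitfall in repeating theta, with 0.700 of partner per starting material, is to treat partner as the limiting reagent and to watch it as the end of the run.

in all of them: starting material 1.3 M
- south: partner 0.74 M; run made earlier
- south-west: partner 1.3 M; run made earlier
- epsilon: partner 1.20 M; time 8.0 h
- theta: partner 0.910 M; time 8.0 h
- gamma: partner 1.50 M; time 8.0 h

| run | time / h | starting material / % | intermediate / % | product / % |
|---|---|---|---|---|
| south | 0.417 | 88.5 | 3.0 | 0 |
| south | 0.833 | 79.9 | 6.7 | 0 |
| south | 1.50 | 66.6 | 11.4 | 0.9 |
| south | 3.00 | 40.7 | 21.8 | 0.9 |
| south | 6.00 | 18.8 | 28.4 | 3.2 |
| south-west | 0.417 | 87.7 | 4.1 | 0.5 |
| south-west | 0.833 | 79.1 | 10.0 | 0.1 |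
| south-west | 1.50 | 63.1 | 11.5 | 1.3 |
| south-west | 3.00 | 42.7 | 20.3 | 3.5 |
| south-west | 6.00 | 15.9 | 24.9 | 8.1 |

(readings scatter by 1 percentage point)

- the analysis behind the earlier runs scatters by 1 percentage point, standard deviation
- a reading of starting material is of its free form alone

* which of these there is most of at the end, counted by the starting material in it, epsilon (starting material / product / intermediate)
* which of these there is most of at the end, counted by the starting material in it, theta (starting material / product / intermediate)
* which of these there is most of at the end, counted by the starting material in it, gamma (starting material / product / intermediate)
* the largest of these amounts at the end, in percent of the starting material charged, epsilon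
* the largest of these amounts at the end, in percent of the starting material charged, theta
* the largest of these amounts at the end, in percent of the starting material charged, gamma

1. The bench rule says that the reagent charged in the smaller amount caps the product. I assume that one partner goes into each product, so in theta the cap stands at 70.0% of the starting material charged.

2. I write the balance of partner. For theta the number I need is 1.43: this partner cost, the charge of starting material over the charge of partner, multiplied by the fraction of starting material present as product, gives the fraction of its own charge that partner has spent.

3. The bench rule starts to matter where that product of cost and fraction nears the whole charge. The south run, with 3.2% product at 6.00 h, has spent 5.62% of its partner. The south-west run, with 8.1%, has spent 8.10%, far less than its charge. Both readings carry a scatter of 1 percentage point.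

4. So I treat partner as staying near its charge, which makes the step from intermediate to product pseudo-first-order. The intermediate reading at 6.00 h is higher in the south run than in the richer south-west run. I therefore expect intermediate to lead, standing higher in theta, which has less partner than epsilon and gamma, and lower in gamma, which has more partner than epsilon and theta. Taking 8.1% as a rough guess for product in theta at 8.0 h, the cost puts the spending of partner there at 11.6% of its charge. The amount to watch is intermediate, not partner.

5. The forecast gives intermediate at 23% in epsilon, 27% in theta and 19.5% in gamma: “Intermediate leads in all three, though gamma is close.”

6. The flasks give intermediate at 25.9% in epsilon, intermediate at 28.0% in theta and intermediate at 24.0% in gamma.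

    starting material → intermediate (k = 3.20 × 10⁻⁵ s⁻¹)
    partner + intermediate ⇌ product (K = 53.0 M⁻¹, k = 1.50 × 10⁻⁵ M⁻¹ s⁻¹)
    starting material ⇌ dormant form (K = 16.0, k = 5.10 × 10⁻⁵ s⁻¹)

At the cost above, the 7.74% of product in theta spends 11.1% of its partner, leaving 89%. In gamma, the forward step to product taken alone gives partner a half-life of 63 h at 1.94 h, longer than the run of 8.0 h. The same forward step gives intermediate in gamma a half-life of 9.5 h at 8.00 h, also longer than the run. The neighbour flask, gamma repeated with 2.5 M of partner, has a cost of 0.520, so its 17.1% of product spends 8.90% of its partner. Computed, that neighbour flask holds 91% of its partner and 18.6% intermediate.

(The readings were computed from invented constants; the scatter is artificial.)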